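(The numbers of this flask were drawn at random within sensible limits; the result is computed.)

If a two-state system starts wholly in one state and nothing else pushes on it, it relaxes at the sum of its two rate constants, however busy its surroundings are. This flask is such a case, since the first step hands J back unchanged and J is charged without E.

L 0.80 M; Z 1.50 equiv; Q 0.160 M; J 0.5 mol%

    L + Z + J → L.Z + J, rate k1*[L]*[Z]*[J]/(1 + ([L]/sat1)) (sat1 = 0.84 M, k1 = 0.37 M⁻² s⁻¹)
    Z + Q → Z.Q (k2 = 0.0041 M⁻¹ s⁻¹)
    J ⇌ E (K3 = 0.36, k3 = 9.9 × 10⁻⁴ s⁻¹)

1. the form that holds most of the catalyst when 30 % of the L are converted (J / E)
2. its share of the catalyst then

I carry one quantity: the relaxation rate λ of the pair, the forward constant of J to E plus the back constant, 0.224 min⁻¹. At equilibrium J holds 73.5 % of the catalyst, more than E. Its share at any time is that figure plus an excess which starts at 26.5 % and dies as exp(−λt). So I need the time to the asked conversion, when [L] stands at 0.560 M.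

I bracket that time with two extreme flasks, both with a catalyst charge of 0.00400 M. In the fast one, Q takes no Z and the first step sees the whole catalyst as J. In the slow one, Q takes its whole charge from Z at once and the first step sees J at its equilibrium share from the start. These extremes serve for the time alone; the share then comes from the relaxation. In each, [J] is constant and [Z] − [L] is a constant d, 0.400 M or 0.240 M. The rate law then integrates in closed form: the time is the log change of [L]/[Z] over d, plus the log change of [Z] over sat, all divided by the first step's constant times [J].

| extreme flask | time | share of J from exp(−λt) at that time |
|---|---|---|
| fast | 6.75 min | 79.3 % |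
| slow | 10.8 min | 75.9 % |

I expect the real time between the two, since the real flask's [J] and Z.Q should each lie between the extremes. The exponential squeezes a spread of 4.05 min in time into 3.4 percentage points of share, so I say J, inside that range. The forecast says J at 77 %, with the conversion reached “when the equilibration is mostly but not fully complete”.

The simulation gives J at 77.3 %, reached at 8.72 min. The relaxation rate turns that time into 77.3 %. At 3.00 min it gives 87.0 %, and the flask holds 87.0 % of its catalyst as J. The apparent order in J at the asked conversion stands at 1.2 because E falls back to J. The same run without that return reaches 1.9.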